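The numbers are those of an exercise; what happens was integrated by code.

A leftover was built into this flask: each open intermediate took one partner or one capture agent, and I saw that those two charges together exceeded the starting material by 0.900 M.

starting material 1.0 M; partner 0.900 M; capture agent 1.00 M; catalyst 4.8 mM; time 30 h

    starting material + catalyst → catalyst + open intermediate (k1 = 10 /M/min)
    partner + catalyst + open intermediate → catalyst + target (k2 = 16 /M²/min)
    open intermediate + capture agent → trapped intermediate (k3 = 0.044 /M/min)

- the reaction counts as stopped when no species that holds the starting material changes by six tenths of a point or more over the second half of the time
- run time (flask): 30 h

- which holds at 30 h: what has brought the reaction to rest, or that it has not come to rest (it is still moving / the partner has run out first / no working catalyst is left / all of the starting material has reacted)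
- share of the starting material used up at 30 h
- target at 30 h, in percent of the starting material charged
- trapped intermediate at 30 h, in percent of the starting material charged

Two numbers looked contradictory to me. The target step had the constant 16 /M²/min and the capture step 0.044 /M/min, yet I expected the two channels to run nearly level. The target step also carried [catalyst], however, and that stayed at 4.8 mM because the step gave it back. So I carried the selectivity factor: the constant of the target step times [catalyst], divided by the constant of the capture step, which came to 1.75. Target formed faster than trapped intermediate by that factor times [partner]/[capture agent].

At the start that ratio was 1.57, a target share of 61.1 %. At half conversion, with both reagents reduced at that share, it had dropped to 1.29. That share, 56.3 %, I took for the whole run, so I committed to target 56.3 % and trapped intermediate 43.7 %. The starting material had a half-life of 14.4 min, far shorter than the run. I therefore expected conversion 100 % and the end state all of the starting material has reacted.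

The forecast said all of the starting material has reacted, conversion 100 %, target 56.7 % and trapped intermediate 43.3 %, “with that ratio falling as the partner depletes”. My target figure was 0.4 percentage points lower.

The flask gave all of the starting material has reacted, with conversion 100 %, target 56.6 % and trapped intermediate 43.4 %.

In the flask, ln of the partner left (37 %) over ln of the capture agent left (57 %) read 1.75, beside the selectivity factor of 1.75. In the neighbour flask with 0.0019 M of catalyst, the selectivity factor was 0.691, the leftovers of 54 % partner and 41 % capture agent read 0.691, and the target stood at 41.2 %.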